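**Plan**
- Cuts: C3'–CH2 (ring B prenyl, back to a 4'-O-(1,1-dimethylallyl) ether), O1–C2 (ring C), C4–C4a (aryl ketone) and C8–CH2 (ring A prenyl), besides the O-protecting groups.
- Forward: rings A and B are bought as arenes (resorcinol, D-tyrosine). Ring A is prenylated at C8 and joined to the tyrosine-derived amide through C4–C4a. Ring C, the only ring that is made, is closed by oxidation at C2 (O1–C2). The ring B prenyl group follows by O-allylation and Claisen rearrangement, and a global deprotection ends the route.
- Enabling feature: C2 is benzylic and para to the 4'-OH of ring B, so two-electron oxidation of that phenol makes C2 the electrophilic carbon of a para-quinone methide within reach of the O1 phenol of ring A. Ring B–C2–C3–C4 is the aryl–CH2–CH(X)–CO skeleton of tyrosine with C3 at the α-carbon.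
- Stereochemistry: C3 (R) is the α-carbon of D-tyrosine, carried over by diazotisation with net retention. C2 (R) is set in the ring closure, trans to the C3 silyl ether.

Key step: step 9

Remarks: flavanone numbering (O1, C2, C3, C4, C4a, C5–C8, C8a; ring B primed) is used for all intermediates, open-chain ones included. TBS = tert-butyldimethylsilyl, MOM = methoxymethyl, prenyl = 3-methylbut-2-en-1-yl.
Assumption: DDQ is taken as the two-electron oxidant, because a one-electron surface oxidant such as Ag2O is expected to give aryloxyl coupling with a phenol that has no ortho substituents.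

**Step 1**
Reactants: 1 D-tyrosine
Product: 4 (R)-2-hydroxy-3-(4-hydroxyphenyl)propanoic acid, via diazonium carboxylate 2 (not isolated), via alpha-lactone 3 (not isolated)
Conditions: NaNO2, 1 M aq H2SO4, 0 °C → rt
Reagents that add atoms: water, O
Why: Diazotisation of an α-amino acid with neighbouring-group participation: the carboxylate displaces N2 from 2 to give 3 and water opens 3 at the alkyl carbon, two inversions that leave the chiral-pool centre (future C3) with the (R) configuration of D-tyrosine.

**Step 2**
Reactants: 4 (R)-2-hydroxy-3-(4-hydroxyphenyl)propanoic acid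
Product: 5 (R)-2-hydroxy-3-(4-hydroxyphenyl)-N-methoxy-N-methylpropanamide
Conditions: MeNH(OMe)·HCl, EDC·HCl, HOBt, N-methylmorpholine, DMF, 0 °C → rt
Reagents that add atoms: N,O-dimethylhydroxylamine hydrochloride, CNOC.Cl
Why: Carbodiimide/HOBt amide coupling, in which the amine should outcompete the phenol and the secondary alcohol for the activated acid and an α-hydroxy acid is not prone to racemisation.

**Step 3**
Reactants: 5 (R)-2-hydroxy-3-(4-hydroxyphenyl)-N-methoxy-N-methylpropanamide
Product: 6 (R)-2-(tert-butyldimethylsilyloxy)-3-[4-(tert-butyldimethylsilyloxy)phenyl]-N-methoxy-N-methylpropanamide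
Conditions: TBSCl (2.5 equiv), imidazole, DMF, rt
Reagents that add atoms: tert-butyldimethylsilyl chloride, CC(C)(C)[Si](C)(C)Cl
Why: Imidazole-promoted silyl ether formation on both hydroxyls gives an aryl and an alkyl silyl ether that tolerate the organolithium of step 6 and can later be told apart by fluoride.

**Step 4**
Reactants: 7 resorcinol
Product: 8 1,3-bis(methoxymethoxy)benzene
Conditions: MOMCl (2.4 equiv), i-Pr2NEt, CH2Cl2, 0 °C → rt
Reagents that add atoms: chloromethyl methyl ether, COCCl
Why: O-alkylation of the phenols with an α-chloro ether installs acetals that serve both as protection and as directing groups for the two lithiations.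

**Step 5**
Reactants: 8 1,3-bis(methoxymethoxy)benzene, 9 prenyl bromide
Product: 11 1,3-bis(methoxymethoxy)-2-(3-methylbut-2-en-1-yl)benzene, via 2-lithio arene 10 (not isolated)
Conditions: n-BuLi, THF, 0 °C → rt; then 9, 0 °C → rt
Reagents that add atoms: none
Why: Directed ortho-metalation at the C–H flanked by both OMOM groups, followed by SN2 alkylation of the aryllithium at the primary carbon of the allylic bromide, places the prenyl group at the future C8.

**Step 6**
Reactants: 11 1,3-bis(methoxymethoxy)-2-(3-methylbut-2-en-1-yl)benzene, 6 (R)-2-(tert-butyldimethylsilyloxy)-3-[4-(tert-butyldimethylsilyloxy)phenyl]-N-methoxy-N-methylpropanamide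
Product: 13 (R)-1-[2,4-bis(methoxymethoxy)-3-prenylphenyl]-2-(tert-butyldimethylsilyloxy)-3-[4-(tert-butyldimethylsilyloxy)phenyl]propan-1-one, via 4-lithio arene 12 (not isolated)
Conditions: 11 (1.5 equiv), n-BuLi, TMEDA, THF, 0 °C; then 6, −78 → −20 °C; sat. aq NH4Cl
Reagents that add atoms: none
Why: A second directed ortho-metalation (ring C–H ortho to OMOM, the two positions being equivalent) and a Weinreb ketone synthesis form C4–C4a; the N-methoxy-N-methylamide takes up one aryl group only and the cold, non-protic conditions should leave the silyloxy-bearing carbon untouched.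

**Step 7**
Reactants: 13 (R)-1-[2,4-bis(methoxymethoxy)-3-prenylphenyl]-2-(tert-butyldimethylsilyloxy)-3-[4-(tert-butyldimethylsilyloxy)phenyl]propan-1-one
Product: 14 (R)-2-(tert-butyldimethylsilyloxy)-3-[4-(tert-butyldimethylsilyloxy)phenyl]-1-[2-hydroxy-4-(methoxymethoxy)-3-prenylphenyl]propan-1-one
Conditions: MgBr2·OEt2 (3 equiv), CH2Cl2, 0 °C → rt; aqueous work-up
Reagents that add atoms: none
Why: Chelation-assisted ortho-selective cleavage of an aryl alkyl ether by a magnesium halide: Mg bridges the ketone oxygen and the O1 acetal oxygen so that bromide removes only this methoxymethyl group, while the O7 acetal and both silyl ethers, which cannot form such a chelate, should stay.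

**Step 8**
Reactants: 14 (R)-2-(tert-butyldimethylsilyloxy)-3-[4-(tert-butyldimethylsilyloxy)phenyl]-1-[2-hydroxy-4-(methoxymethoxy)-3-prenylphenyl]propan-1-one
Product: 15 (R)-2-(tert-butyldimethylsilyloxy)-1-[2-hydroxy-4-(methoxymethoxy)-3-prenylphenyl]-3-(4-hydroxyphenyl)propan-1-one
Conditions: KHF2 (2.5 equiv), MeOH, rt
Reagents that add atoms: none
Why: Chemoselective fluoride cleavage of the aryl silyl ether (phenoxide is the better leaving group) under near-neutral conditions should spare the secondary alkyl silyl ether and the acetal.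

**Step 9**
Reactants: 15 (R)-2-(tert-butyldimethylsilyloxy)-1-[2-hydroxy-4-(methoxymethoxy)-3-prenylphenyl]-3-(4-hydroxyphenyl)propan-1-one
Product: 17 (2R,3R)-3-(tert-butyldimethylsilyloxy)-2-(4-hydroxyphenyl)-7-(methoxymethoxy)-8-prenylchroman-4-one, via para-quinone methide 16 (not isolated)
Conditions: DDQ (1.0 equiv), CH2Cl2 (0.01 M), 0 °C → rt
Reagents that add atoms: none
Why: Proposed new method: DDQ takes a hydride equivalent from the para-hydroxybenzylic CH2 (future C2) of ring B, the only electron-rich free phenol since the ring A phenol is acyl-deactivated and hydrogen-bonded to the ketone, to give para-quinone methide 16, whose exocyclic carbon is attacked by the O1 phenol in an oxa-1,6-conjugate addition that forms O1–C2 and restores the aromaticity of ring B. The closest known reaction types are the DDQ oxidation of 4-alkylphenols to para-quinone methides that are trapped by oxygen nucleophiles, intramolecular oxa-1,6-additions to such methides, and the DDQ cyclodehydrogenation of 2'-hydroxydihydrochalcones; new is the use on an α-silyloxy dihydrochalcone with relay of configuration. Ring C closes in a 6-exo-trig mode. The new stereocentre C2 is controlled by C3: allylic 1,3-strain in 16 keeps the C3–H in the plane of the methide, so the tethered phenol adds to the face opposite the OTBS group and gives the 2,3-trans (2R,3R) ring with both substituents equatorial, the same isomer that equilibration through reversible ring opening would favour. The step needs chemoselectivity (oxidation of ring B, not of the ring A ortho-prenylphenol or of the product) and must outrun loss of the acidic C3–H from 16 to the achiral α-silyloxychalcone; the deactivated ring A phenol, the absence of base, high dilution, one equivalent of oxidant and low temperature are meant to secure this.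

**Step 10**
Reactants: 18 2-methylbut-3-en-2-ol
Product: 20 isobutyl 2-methylbut-3-en-2-yl carbonate, via lithium alkoxide 19 (not isolated)
Conditions: n-BuLi, THF, −78 °C; then i-BuOCOCl, −78 °C → rt
Reagents that add atoms: isobutyl chloroformate, CC(C)COC(=O)Cl
Why: O-acylation of a lithium alkoxide with a chloroformate, the prior deprotonation being needed because the tertiary allylic alcohol is a poor nucleophile.

**Step 11**
Reactants: 17 (2R,3R)-3-(tert-butyldimethylsilyloxy)-2-(4-hydroxyphenyl)-7-(methoxymethoxy)-8-prenylchroman-4-one, 20 isobutyl 2-methylbut-3-en-2-yl carbonate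
Product: 21 (2R,3R)-3-(tert-butyldimethylsilyloxy)-7-(methoxymethoxy)-2-[4-(2-methylbut-3-en-2-yloxy)phenyl]-8-prenylchroman-4-one
Conditions: 20 (2 equiv), Pd(PPh3)4 (5 mol%), THF, 0 °C → rt
Reagents that add atoms: none
Why: Tsuji–Trost O-allylation: zerovalent palladium ionises the tertiary carbonate with loss of CO2, the released alkoxide deprotonates the phenol, and the phenoxide attacks the more substituted end of the 1,1-dimethylallyl complex, giving the tertiary ether without added base so that C2 and C3 should not be disturbed.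

**Step 12**
Reactants: 21 (2R,3R)-3-(tert-butyldimethylsilyloxy)-7-(methoxymethoxy)-2-[4-(2-methylbut-3-en-2-yloxy)phenyl]-8-prenylchroman-4-one
Product: 23 (2R,3R)-3-(tert-butyldimethylsilyloxy)-2-(4-hydroxy-3-prenylphenyl)-7-(methoxymethoxy)-8-prenylchroman-4-one, via ortho-dienone 22 (not isolated)
Conditions: PhMe, 110 °C (sealed tube)
Reagents that add atoms: none
Why: Aromatic Claisen rearrangement ([3,3]-sigmatropic shift) to an ortho position of ring B (the two are equivalent, the para position is blocked), followed by tautomerisation of 22, turns the tertiary ether into the C3' prenyl group under neutral heat that should leave the trans-2,3 centres alone.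

**Step 13**
Reactants: 23 (2R,3R)-3-(tert-butyldimethylsilyloxy)-2-(4-hydroxy-3-prenylphenyl)-7-(methoxymethoxy)-8-prenylchroman-4-one
Product: 24 3-hydroxyglabrol, (2R,3R)-3,7-dihydroxy-2-(4-hydroxy-3-prenylphenyl)-8-prenylchroman-4-one
Conditions: 3 M aq HCl, MeOH, 45 °C
Reagents that add atoms: none
Why: Acid-catalysed solvolysis removes the acetal and the silyl ether together; methanolic HCl at moderate temperature is the usual unmasking of MOM ethers of ortho-prenylphenols and should be too mild to cyclise the prenyl groups or to open ring C, so the (2R,3R) configuration is kept.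

**Compound list**
1 | D-tyrosine, (R)-2-amino-3-(4-hydroxyphenyl)propanoic acid | N[C@H](Cc1ccc(O)cc1)C(=O)O | starting material
2 | (R)-2-diazonio-3-(4-hydroxyphenyl)propanoate (diazonium carboxylate, not isolated) | N#[N+][C@H](Cc1ccc(O)cc1)C(=O)[O-] | intermediate
3 | (S)-3-(4-hydroxybenzyl)oxiran-2-one (alpha-lactone, not isolated) | O=C1O[C@H]1Cc1ccc(O)cc1 | intermediate
4 | (R)-2-hydroxy-3-(4-hydroxyphenyl)propanoic acid | O[C@H](Cc1ccc(O)cc1)C(=O)O | intermediate
5 | (R)-2-hydroxy-3-(4-hydroxyphenyl)-N-methoxy-N-methylpropanamide | O[C@H](Cc1ccc(O)cc1)C(=O)N(C)OC | intermediate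
6 | (R)-2-(tert-butyldimethylsilyloxy)-3-[4-(tert-butyldimethylsilyloxy)phenyl]-N-methoxy-N-methylpropanamide | CC(C)(C)[Si](C)(C)O[C@H](Cc1ccc(O[Si](C)(C)C(C)(C)C)cc1)C(=O)N(C)OC | intermediate
7 | resorcinol | Oc1cccc(O)c1 | starting material
8 | 1,3-bis(methoxymethoxy)benzene | COCOc1cccc(OCOC)c1 | intermediate
9 | prenyl bromide, 1-bromo-3-methylbut-2-ene | CC(C)=CCBr | starting material
10 | [2,6-bis(methoxymethoxy)phenyl]lithium (2-lithio arene, not isolated) | COCOc1cccc(OCOC)c1[Li] | intermediate
11 | 1,3-bis(methoxymethoxy)-2-(3-methylbut-2-en-1-yl)benzene | COCOc1cccc(OCOC)c1CC=C(C)C | intermediate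
12 | [2,4-bis(methoxymethoxy)-3-(3-methylbut-2-en-1-yl)phenyl]lithium (4-lithio arene, not isolated) | COCOc1ccc([Li])c(OCOC)c1CC=C(C)C | intermediate
13 | (R)-1-[2,4-bis(methoxymethoxy)-3-prenylphenyl]-2-(tert-butyldimethylsilyloxy)-3-[4-(tert-butyldimethylsilyloxy)phenyl]propan-1-one | CC(C)(C)[Si](C)(C)O[C@H](Cc1ccc(O[Si](C)(C)C(C)(C)C)cc1)C(=O)c1ccc(OCOC)c(CC=C(C)C)c1OCOC | intermediate
14 | (R)-2-(tert-butyldimethylsilyloxy)-3-[4-(tert-butyldimethylsilyloxy)phenyl]-1-[2-hydroxy-4-(methoxymethoxy)-3-prenylphenyl]propan-1-one | CC(C)(C)[Si](C)(C)O[C@H](Cc1ccc(O[Si](C)(C)C(C)(C)C)cc1)C(=O)c1ccc(OCOC)c(CC=C(C)C)c1O | intermediate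
15 | (R)-2-(tert-butyldimethylsilyloxy)-1-[2-hydroxy-4-(methoxymethoxy)-3-prenylphenyl]-3-(4-hydroxyphenyl)propan-1-one (precursor of the key step) | CC(C)(C)[Si](C)(C)O[C@H](Cc1ccc(O)cc1)C(=O)c1ccc(OCOC)c(CC=C(C)C)c1O | intermediate
16 | (R)-2-(tert-butyldimethylsilyloxy)-1-[2-hydroxy-4-(methoxymethoxy)-3-prenylphenyl]-3-(4-oxocyclohexa-2,5-dien-1-ylidene)propan-1-one (para-quinone methide, not isolated) | CC(C)(C)[Si](C)(C)O[C@H](C=C1C=CC(=O)C=C1)C(=O)c1ccc(OCOC)c(CC=C(C)C)c1O | intermediate
17 | (2R,3R)-3-(tert-butyldimethylsilyloxy)-2-(4-hydroxyphenyl)-7-(methoxymethoxy)-8-prenylchroman-4-one (product of the key step) | Oc1ccc(cc1)[C@H]1Oc2c(CC=C(C)C)c(OCOC)ccc2C(=O)[C@@H]1O[Si](C)(C)C(C)(C)C | intermediate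
18 | 2-methylbut-3-en-2-ol | CC(C)(O)C=C | starting material
19 | lithium 2-methylbut-3-en-2-olate (not isolated) | [Li]OC(C)(C)C=C | intermediate
20 | isobutyl 2-methylbut-3-en-2-yl carbonate | CC(C)COC(=O)OC(C)(C)C=C | intermediate
21 | (2R,3R)-3-(tert-butyldimethylsilyloxy)-7-(methoxymethoxy)-2-[4-(2-methylbut-3-en-2-yloxy)phenyl]-8-prenylchroman-4-one | C=CC(C)(C)Oc1ccc(cc1)[C@H]1Oc2c(CC=C(C)C)c(OCOC)ccc2C(=O)[C@@H]1O[Si](C)(C)C(C)(C)C | intermediate
22 | (2R,3R)-3-(tert-butyldimethylsilyloxy)-7-(methoxymethoxy)-2-[4-oxo-3-prenylcyclohexa-1,5-dien-1-yl]-8-prenylchroman-4-one (ortho-dienone, both epimers at the prenyl-bearing ring carbon, not isolated) | O=C1C=CC(=CC1CC=C(C)C)[C@H]1Oc2c(CC=C(C)C)c(OCOC)ccc2C(=O)[C@@H]1O[Si](C)(C)C(C)(C)C | intermediate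
23 | (2R,3R)-3-(tert-butyldimethylsilyloxy)-2-(4-hydroxy-3-prenylphenyl)-7-(methoxymethoxy)-8-prenylchroman-4-one | CC(C)=CCc1cc(ccc1O)[C@H]1Oc2c(CC=C(C)C)c(OCOC)ccc2C(=O)[C@@H]1O[Si](C)(C)C(C)(C)C | intermediate
24 | 3-hydroxyglabrol, (2R,3R)-3,7-dihydroxy-2-(4-hydroxy-3-prenylphenyl)-8-prenylchroman-4-one | CC(C)=CCc1cc([C@H]2Oc3c(ccc(O)c3CC=C(C)C)C(=O)[C@@H]2O)ccc1O | target

**Total step count:** 13
**Longest linear sequence:** 10 steps (steps 1, 2, 3, 6, 7, 8, 9, 11, 12, 13, from D-tyrosine)

**Steps most likely to fail**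

1. Step 9 (proposed new method).
   - What may go wrong: the quinone methide may lose the C3 proton faster than it cyclises, which would drain material into the achiral α-silyloxychalcone. DDQ may go on to dehydrogenate the product across C2–C3 or attack the allylic CH2 of the ring A prenyl group. Intermolecular phenol addition to the methide may also compete.
   - Fallback (known chemistry): a chalcone epoxide route that sets out from aryllithium 12 (made from 11 as in step 6) and comes back at 17. Quenching 12 with N-methoxy-N-methylacetamide should give the acetophenone 1-[2,4-bis(methoxymethoxy)-3-prenylphenyl]ethanone F1. Claisen–Schmidt condensation with 4-(allyloxy)benzaldehyde (KOH, EtOH) should give the chalcone (E)-3-[4-(allyloxy)phenyl]-1-[2,4-bis(methoxymethoxy)-3-prenylphenyl]prop-2-en-1-one F2. Juliá–Colonna epoxidation (poly-L-leucine, urea–H2O2, DBU, THF) should give the (αR,βS)-epoxide F3. Methanolic HCl removes both acetals, and the freed O1 phenol opens the epoxide at the benzylic carbon with inversion to give (2R,3R)-2-[4-(allyloxy)phenyl]-3,7-dihydroxy-8-prenylchroman-4-one F4. MOMCl/i-Pr2NEt protects the acidic 7-OH to give the 7-O-methoxymethyl ether F5. TBSOTf/2,6-lutidine silylates O3 to give the 3-O-silyl ether F6. Pd(PPh3)4 with morpholine removes the allyl group and returns 17.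

2. Step 7.
   - What may go wrong: loss of chelation control, so that the magnesium halide also cleaves the O7 acetal, or cleaves or shifts the C3 silyl ether.
   - Fallback: exhaustive cleavage followed by selective re-protection, from 13 back to 14. Both aryl acetals of 13 are removed under non-protic conditions (TMSOTf, 2,2'-bipyridyl, CH2Cl2, 0 °C; then water) to give the resorcinol ketone (R)-2-(tert-butyldimethylsilyloxy)-3-[4-(tert-butyldimethylsilyloxy)phenyl]-1-(2,4-dihydroxy-3-prenylphenyl)propan-1-one F7. MOMCl (1.05 equiv) with i-Pr2NEt then alkylates only O7, because the O1 phenol is locked in a hydrogen bond to the ketone, and gives 14.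

3. Step 6.
   - What may go wrong: deprotonation at the doubly activated benzylic–allylic CH2 of the prenyl group instead of the ring C–H would give regioisomeric or allyl-transposed ketones. Proton transfer from the α-C–H of the amide would return starting materials.
   - Fallback: fix the site of the metal by halogen–lithium exchange, from 8 back to 12. NBS in MeCN brominates 8 para to one OMOM group to give 1-bromo-2,4-bis(methoxymethoxy)benzene F8. Lithium 2,2,6,6-tetramethylpiperidide (THF, −78 °C) deprotonates the C–H between the two OMOM groups without touching the bromide, and prenyl bromide gives 1-bromo-2,4-bis(methoxymethoxy)-3-prenylbenzene F9. Exchange with n-BuLi at −78 °C is faster than any deprotonation and delivers 12, which is acylated with 6 as in step 6.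

**Further compounds**
F1 | step 9 | 1-[2,4-bis(methoxymethoxy)-3-prenylphenyl]ethanone | CC(=O)c1ccc(OCOC)c(CC=C(C)C)c1OCOC
F2 | step 9 | (E)-3-[4-(allyloxy)phenyl]-1-[2,4-bis(methoxymethoxy)-3-prenylphenyl]prop-2-en-1-one | C=CCOc1ccc(/C=C/C(=O)c2ccc(OCOC)c(CC=C(C)C)c2OCOC)cc1
F3 | step 9 | [(2R,3S)-3-(4-(allyloxy)phenyl)oxiran-2-yl][2,4-bis(methoxymethoxy)-3-prenylphenyl]methanone | C=CCOc1ccc(cc1)[C@@H]1O[C@H]1C(=O)c1ccc(OCOC)c(CC=C(C)C)c1OCOC
F4 | step 9 | (2R,3R)-2-[4-(allyloxy)phenyl]-3,7-dihydroxy-8-prenylchroman-4-one | C=CCOc1ccc(cc1)[C@H]1Oc2c(CC=C(C)C)c(O)ccc2C(=O)[C@@H]1O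
F5 | step 9 | (2R,3R)-2-[4-(allyloxy)phenyl]-3-hydroxy-7-(methoxymethoxy)-8-prenylchroman-4-one | C=CCOc1ccc(cc1)[C@H]1Oc2c(CC=C(C)C)c(OCOC)ccc2C(=O)[C@@H]1O
F6 | step 9 | (2R,3R)-2-[4-(allyloxy)phenyl]-3-(tert-butyldimethylsilyloxy)-7-(methoxymethoxy)-8-prenylchroman-4-one | C=CCOc1ccc(cc1)[C@H]1Oc2c(CC=C(C)C)c(OCOC)ccc2C(=O)[C@@H]1O[Si](C)(C)C(C)(C)C
F7 | step 7 | (R)-2-(tert-butyldimethylsilyloxy)-3-[4-(tert-butyldimethylsilyloxy)phenyl]-1-(2,4-dihydroxy-3-prenylphenyl)propan-1-one | CC(C)(C)[Si](C)(C)O[C@H](Cc1ccc(O[Si](C)(C)C(C)(C)C)cc1)C(=O)c1ccc(O)c(CC=C(C)C)c1O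
F8 | step 6 | 1-bromo-2,4-bis(methoxymethoxy)benzene | COCOc1ccc(Br)c(OCOC)c1
F9 | step 6 | 1-bromo-2,4-bis(methoxymethoxy)-3-(3-methylbut-2-en-1-yl)benzene | COCOc1ccc(Br)c(OCOC)c1CC=C(C)C
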